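Maple and elm are the same flask, read at different times. A single-handed catalyst, woken from its precatalyst, consumes left-handed substrate; at Tuesday's last reading less of it stood than of its mirror image.

| flask | left-handed substrate | right-handed substrate | gas | precatalyst | remark | time |
|---|---|---|---|---|---|---|
| Saturday's | 15 mM | 15 mM | 1.9 mM (held) | 41 µM | run made earlier |  |
| Tuesday's | 15 mM | 15 mM | 1.9 mM (held) | 92 µM | run made earlier |  |
| maple | 15 mM | 15 mM | 1.9 mM (held) | 61 µM |  | 4.0 min |
| elm | 15 mM | 15 mM | 1.9 mM (held) | 61 µM |  | 15 min |

Saturday's run (percent of the left-handed substrate and right-handed substrate together charged)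

| time / min | right-handed substrate / % | left-handed substrate / % | left-handed product / % |
|---|---|---|---|
| 0.667 | 50.5 | 48.4 | 0.9 |
| 1.50 | 50.2 | 44.7 | 4.6 |
| 3.00 | 50.3 | 34.9 | 15.2 |
| 5.00 | 49.4 | 23.6 | 27.5 |

Tuesday's run (percent of the left-handed substrate and right-handed substrate together charged)

| time / min | right-handed substrate / % | left-handed substrate / % | left-handed product / % |
|---|---|---|---|
| 0.667 | 49.9 | 47.1 | 3.0 |
| 1.50 | 49.0 | 39.9 | 10.1 |
| 3.00 | 48.4 | 22.8 | 25.7 |
| 5.00 | 48.0 | 9.3 | 41.1 |

- catalyst is single-handed; left-handed substrate and right-handed substrate are mirror images of each other, charged as a racemate, each of them at the stated concentration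
- the analysis behind the earlier runs scatters by 0.5 percentage points, standard deviation
- at the start none of the gas is in solution
- an excess is below zero if the other one leads

- the winner by excess of right-handed substrate over left-handed substrate among what is left of the two; "neither" if no more than 2 percentage points parts them (maple / elm / neither)
- excess of right-handed substrate over left-handed substrate among what is left of the two at the end, maple
- excess of right-handed substrate over left-handed substrate among what is left of the two at the end, elm

I used a bench rule: treat the loss of left-handed substrate as pseudo-first-order, falling by a factor e every lifetime, with the lifetime inversely proportional to the precatalyst charged. Tuesday's last two readings, scaled to this charge, gave a lifetime of 3.36 min. Saturday's pair, from a separate run, gave 3.44 min.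

The rule fails at the start. Run back from Tuesday's last reading, the line begins at 1.25 min, not at zero. That lag is 0.312 of maple's time but 0.0832 of elm's, so I counted lifetimes from the lag.

Tuesday's losses gave a selectivity factor of 41.2, a rough reading, and I took the right-handed lifetime as the left-handed one multiplied by that factor. My reckoning left 22.1% left-handed substrate in maple and 0.839% in elm. The excesses came to 37.9% and 96.4%.

The forecast named elm, with 38% (33% to 43%) for maple and 97% (90% to 99.5%) for elm, “assuming no catalyst death, which the runs cannot exclude”. Its elm figure stands slightly above mine.

The flask gave elm, with 38.2% for maple and 99.0% for elm.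

    coupling partner + catalyst + left-handed substrate → catalyst + left-handed product (k = 98500 M⁻² s⁻¹)
    coupling partner + catalyst + right-handed substrate → catalyst + right-handed product (k = 1830 M⁻² s⁻¹)
    coupling partner ⇌ dormant form (K = 2.00, k = 0.0109 s⁻¹)
    precatalyst ⇌ catalyst (K = 1.91, k = 0.00506 s⁻¹)
    gas ⇌ coupling partner, rate k5*(csat - [coupling partner]) (kL = 0.158 s⁻¹)

Time is the main reason for elm's lead: read at maple's time, elm stands at 38.2% instead of 99.0%, so the forecast's winner would fail if that gap went. Maple had 0.818 lifetimes and elm 4.09. The lifetime folds the coupling partner and the waking catalyst into one number. For the neighbour charged with 0.10 mM of precatalyst and read at maple's time, it scales to 2.05 min, and with the same lag my reckoning leaves 13.1% left-handed substrate. That flask holds 13.8%, with an excess of 55.9%.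

The earlier runs and the new flask are simulated for substances that don't exist; the scatter is artificial.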